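**Assumption:** the target has no stereocentre and no hindered axis (five benzene rings joined by freely rotating diaryl ethers), so it is achiral and no step has to set or keep configuration. Compounds 1, 2, 6, 10 and 12 are taken as catalogue chemicals.

**Retrosynthetic overview**
1. Target ⇐ its trideca-O-methyl ether by one global O-demethylation (BBr3); methyl ethers let every ring be bought already oxygenated.
2. Trideca-methyl ether ⇐ Ullmann C–O coupling at the ring C–O–ring D bond: a three-ring phenol (rings A–B–C) plus a two-ring aryl iodide (rings D–E).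
3. Rings A–B–C phenol ⇐ two rounds of SNAr (hindered phenoxide on a fluorobenzaldehyde) followed by Baeyer–Villiger CHO→OH: A–O–B first, then B–O–C.
4. Rings D–E iodide ⇐ ortho-iodination of 2,3,4-trimethoxyphenol, then Chan–Lam O-arylation with the ring E boronic acid.
5. No ring is constructed; the rings are joined in the order A–B, B–C (branch 1), D–E (branch 2), then C–D.

Ring labels: ring A = 2,4,6-trioxygenated terminus, then rings B, C, D, and ring E = 3,4,5-trioxygenated terminus.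

**Route**

Step 1
Reactants: 1 2,4,6-trimethoxyphenol; 2 2-fluoro-4,6-dimethoxybenzaldehyde
Product: 3 2,4-dimethoxy-6-(2,4,6-trimethoxyphenoxy)benzaldehyde
Conditions: Cs2CO3, DMSO, 110 °C, Ar
Reagents that add atoms: none
Why: Nucleophilic aromatic substitution (SNAr) in which the ortho-formyl group activates the C–F carbon toward the cesium phenoxide of 1, fluoride being the best leaving group for addition–elimination.

Step 2
Reactants: 3 2,4-dimethoxy-6-(2,4,6-trimethoxyphenoxy)benzaldehyde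
Product: 5 2,4-dimethoxy-6-(2,4,6-trimethoxyphenoxy)phenol, via aryl formate 4 (not isolated)
Conditions: mCPBA, DCM, 0 °C to rt; aq. NaHCO3 wash; then K2CO3 (cat.), degassed MeOH, rt
Reagents that add atoms: mCPBA (3-chloroperoxybenzoic acid), O=C(OO)c1cccc(Cl)c1
Why: Baeyer–Villiger oxidation in which the very electron-rich aryl group migrates to give the aryl formate, whose methanolysis frees the phenol (net Dakin-type CHO→OH).

Step 3
Reactants: 5 2,4-dimethoxy-6-(2,4,6-trimethoxyphenoxy)phenol; 6 4-fluoro-2,6-dimethoxybenzaldehyde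
Product: 7 4-[2,4-dimethoxy-6-(2,4,6-trimethoxyphenoxy)phenoxy]-2,6-dimethoxybenzaldehyde
Conditions: Cs2CO3, DMSO, 120 °C, Ar
Reagents that add atoms: none
Why: SNAr in which the para-formyl group activates an unhindered C–F carbon (flanked by two H) toward the hindered phenoxide of 5.

Step 4
Reactants: 7 4-[2,4-dimethoxy-6-(2,4,6-trimethoxyphenoxy)phenoxy]-2,6-dimethoxybenzaldehyde
Product: 9 4-[2,4-dimethoxy-6-(2,4,6-trimethoxyphenoxy)phenoxy]-2,6-dimethoxyphenol, via aryl formate 8 (not isolated)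
Conditions: mCPBA, DCM, 0 °C to rt; aq. NaHCO3 wash; then K2CO3 (cat.), degassed MeOH, rt
Reagents that add atoms: mCPBA (3-chloroperoxybenzoic acid), O=C(OO)c1cccc(Cl)c1
Why: Baeyer–Villiger oxidation of a 2,6-dimethoxybenzaldehyde (aryl migration strongly favoured) followed by formate methanolysis gives the syringol-type phenol of ring C.

Step 5
Reactants: 10 2,3,4-trimethoxyphenol
Product: 11 6-iodo-2,3,4-trimethoxyphenol
Conditions: I2 (1.05 equiv), NaHCO3, THF–H2O, 0 °C to rt, dark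
Reagents that add atoms: iodine, II
Why: Electrophilic aromatic iodination of the phenoxide, which directs to its only free ortho carbon (C-6) because the para position carries OMe.

Step 6
Reactants: 11 6-iodo-2,3,4-trimethoxyphenol; 12 (3,4,5-trimethoxyphenyl)boronic acid
Product: 13 1-iodo-3,4,5-trimethoxy-2-(3,4,5-trimethoxyphenoxy)benzene
Conditions: Cu(OAc)2 (2 equiv), pyridine, 4 Å MS, DCM, air, rt
Reagents that add atoms: none
Why: Chan–Lam oxidative O-arylation, which couples di-ortho-substituted phenols with electron-rich arylboronic acids at room temperature and leaves the C–I bond untouched.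

Step 7
Reactants: 9 4-[2,4-dimethoxy-6-(2,4,6-trimethoxyphenoxy)phenoxy]-2,6-dimethoxyphenol; 13 1-iodo-3,4,5-trimethoxy-2-(3,4,5-trimethoxyphenoxy)benzene
Product: 14 1-{4-[2,4-dimethoxy-6-(2,4,6-trimethoxyphenoxy)phenoxy]-2,6-dimethoxyphenoxy}-3,4,5-trimethoxy-2-(3,4,5-trimethoxyphenoxy)benzene
Conditions: CuI (20 mol %), picolinic acid (40 mol %), K3PO4, DMSO, 90 °C, Ar
Reagents that add atoms: none
Why: Ullmann diaryl ether coupling with the CuI/picolinic acid system, which is suited to 2,6-disubstituted phenols and ortho-substituted aryl iodides.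

Step 8
Reactants: 14 1-{4-[2,4-dimethoxy-6-(2,4,6-trimethoxyphenoxy)phenoxy]-2,6-dimethoxyphenoxy}-3,4,5-trimethoxy-2-(3,4,5-trimethoxyphenoxy)benzene
Product: 16 5-{4-[2,4-dihydroxy-6-(2,4,6-trihydroxyphenoxy)phenoxy]-2,6-dihydroxyphenoxy}-4-(3,4,5-trihydroxyphenoxy)benzene-1,2,3-triol (target), via tridecakis(O-dibromoboryl) ether 15 (not isolated)
Conditions: BBr3 (about 3 equiv per OMe), DCM, −78 °C to rt; then H2O, 0 °C, Ar; Sephadex LH-20 (degassed MeOH)
Reagents that add atoms: none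
Why: Lewis-acid ether cleavage in which BBr3 complexes each ArO–Me oxygen and bromide removes the methyl group by SN2, diaryl ether bonds being inert, and hydrolysis of the aryl borates frees the thirteen phenols.

**Compound list**
1 | 2,4,6-trimethoxyphenol (ring A) | COc1cc(OC)c(O)c(OC)c1 | starting material
2 | 2-fluoro-4,6-dimethoxybenzaldehyde (ring B) | COc1cc(F)c(C=O)c(OC)c1 | starting material
3 | 2,4-dimethoxy-6-(2,4,6-trimethoxyphenoxy)benzaldehyde | COc1cc(Oc2c(OC)cc(OC)cc2OC)c(C=O)c(OC)c1 | intermediate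
4 | 2,4-dimethoxy-6-(2,4,6-trimethoxyphenoxy)phenyl formate | COc1cc(Oc2c(OC)cc(OC)cc2OC)c(OC=O)c(OC)c1 | intermediate (not isolated)
5 | 2,4-dimethoxy-6-(2,4,6-trimethoxyphenoxy)phenol | COc1cc(Oc2c(OC)cc(OC)cc2OC)c(O)c(OC)c1 | intermediate
6 | 4-fluoro-2,6-dimethoxybenzaldehyde (ring C) | COc1cc(F)cc(OC)c1C=O | starting material
7 | 4-[2,4-dimethoxy-6-(2,4,6-trimethoxyphenoxy)phenoxy]-2,6-dimethoxybenzaldehyde | COc1cc(Oc2c(OC)cc(OC)cc2Oc2c(OC)cc(OC)cc2OC)cc(OC)c1C=O | intermediate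
8 | 4-[2,4-dimethoxy-6-(2,4,6-trimethoxyphenoxy)phenoxy]-2,6-dimethoxyphenyl formate | COc1cc(Oc2c(OC)cc(OC)cc2Oc2c(OC)cc(OC)cc2OC)cc(OC)c1OC=O | intermediate (not isolated)
9 | 4-[2,4-dimethoxy-6-(2,4,6-trimethoxyphenoxy)phenoxy]-2,6-dimethoxyphenol | COc1cc(Oc2c(OC)cc(OC)cc2Oc2c(OC)cc(OC)cc2OC)cc(OC)c1O | intermediate
10 | 2,3,4-trimethoxyphenol (ring D) | COc1ccc(O)c(OC)c1OC | starting material
11 | 6-iodo-2,3,4-trimethoxyphenol | COc1cc(I)c(O)c(OC)c1OC | intermediate
12 | (3,4,5-trimethoxyphenyl)boronic acid (ring E) | COc1cc(B(O)O)cc(OC)c1OC | starting material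
13 | 1-iodo-3,4,5-trimethoxy-2-(3,4,5-trimethoxyphenoxy)benzene | COc1cc(I)c(Oc2cc(OC)c(OC)c(OC)c2)c(OC)c1OC | intermediate
14 | 1-{4-[2,4-dimethoxy-6-(2,4,6-trimethoxyphenoxy)phenoxy]-2,6-dimethoxyphenoxy}-3,4,5-trimethoxy-2-(3,4,5-trimethoxyphenoxy)benzene (trideca-O-methyl target) | COc1cc(OC)c(Oc2cc(OC)cc(OC)c2Oc2cc(OC)c(Oc3cc(OC)c(OC)c(OC)c3Oc3cc(OC)c(OC)c(OC)c3)c(OC)c2)c(OC)c1 | intermediate
15 | tridecakis(O-dibromoboryl) ether (every OMe of 14 replaced by OBBr2) | BrB(Br)Oc1cc(OB(Br)Br)c(Oc2cc(OB(Br)Br)cc(OB(Br)Br)c2Oc2cc(OB(Br)Br)c(Oc3cc(OB(Br)Br)c(OB(Br)Br)c(OB(Br)Br)c3Oc3cc(OB(Br)Br)c(OB(Br)Br)c(OB(Br)Br)c3)c(OB(Br)Br)c2)c(OB(Br)Br)c1 | intermediate (not isolated)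
16 | 5-{4-[2,4-dihydroxy-6-(2,4,6-trihydroxyphenoxy)phenoxy]-2,6-dihydroxyphenoxy}-4-(3,4,5-trihydroxyphenoxy)benzene-1,2,3-triol (CNP0243665.0, achiral) | Oc1cc(O)c(Oc2cc(O)cc(O)c2Oc2cc(O)c(Oc3cc(O)c(O)c(O)c3Oc3cc(O)c(O)c(O)c3)c(O)c2)c(O)c1 | target

**Totals**
Total step count: 8. Longest linear sequence: 6 (steps 1, 2, 3, 4, 7, 8); steps 5 and 6 form the second branch.

**Three steps most likely to fail, each with a fallback**

Step 7 is the weakest point, because a 2,6-dimethoxyphenol must couple with an electron-rich aryl iodide that carries an ortho aryloxy group. The fallback sets out from 9 and comes back at 14. It abandons the convergent union and attaches ring D by the SNAr chemistry already used in steps 1 and 3, so that the last copper coupling involves an unhindered halide. Rieche formylation (Cl2CHOMe, TiCl4, DCM, 0 °C) of commercial 5-fluoro-1,2,3-trimethoxybenzene, whose two free positions are equivalent, gives 6-fluoro-2,3,4-trimethoxybenzaldehyde F1. Phenol 9 and this aldehyde with Cs2CO3 in DMSO at 120 °C give 6-{4-[2,4-dimethoxy-6-(2,4,6-trimethoxyphenoxy)phenoxy]-2,6-dimethoxyphenoxy}-2,3,4-trimethoxybenzaldehyde F2. mCPBA in DCM turns it into 6-{4-[2,4-dimethoxy-6-(2,4,6-trimethoxyphenoxy)phenoxy]-2,6-dimethoxyphenoxy}-2,3,4-trimethoxyphenyl formate F3, which catalytic K2CO3 in MeOH cleaves to 6-{4-[2,4-dimethoxy-6-(2,4,6-trimethoxyphenoxy)phenoxy]-2,6-dimethoxyphenoxy}-2,3,4-trimethoxyphenol F4. This hindered phenol is then coupled with commercial, unhindered 5-bromo-1,2,3-trimethoxybenzene (CuI, picolinic acid, K3PO4, DMSO, 90 °C) to give 14.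

Step 8 is risky because thirteen methyl ethers must all be cleaved. Partly methylated polyphenols are hard to separate, and the free pyrogallol and phloroglucinol units oxidise in air during work-up. The fallback sets out from 14 and comes back at 16. The crude BBr3 product is not purified as the free phenol but acetylated at once (Ac2O, pyridine, DMAP cat., rt, Ar). This gives 5-{4-[2,4-diacetoxy-6-(2,4,6-triacetoxyphenoxy)phenoxy]-2,6-diacetoxyphenoxy}-4-(3,4,5-triacetoxyphenoxy)benzene-1,2,3-triyl triacetate F5, which is air-stable and can be chromatographed on silica; under-demethylated fractions are separated and sent through BBr3 again. The pure peracetate is then deacetylated without forming phenoxides (degassed HCl in MeOH, rt, Ar) and evaporated to give 16.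

Step 3 is the weaker of the two SNAr steps. Its fluorine is para to an aldehyde that is deactivated by two ortho methoxy donors, and the nucleophile is a bulky, di-ortho-substituted phenoxide. The fallback sets out from 5 and comes back at 9, bypassing 7 and 8, and replaces SNAr plus Baeyer–Villiger by a copper coupling with a protected bromophenol. Commercial 4-bromo-2,6-dimethoxyphenol is benzylated (BnBr, K2CO3, DMF, rt) to 2-(benzyloxy)-5-bromo-1,3-dimethoxybenzene F6. Ullmann coupling of phenol 5 with this unhindered bromide (CuI, picolinic acid, K3PO4, DMSO, 90 °C) gives 2-(benzyloxy)-5-[2,4-dimethoxy-6-(2,4,6-trimethoxyphenoxy)phenoxy]-1,3-dimethoxybenzene F7. Hydrogenolysis (H2, Pd/C, EtOAc–MeOH, rt) removes the benzyl group and gives 9.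

**Further compounds**
F1 | step 7 | 6-fluoro-2,3,4-trimethoxybenzaldehyde | COc1cc(F)c(C=O)c(OC)c1OC
F2 | step 7 | 6-{4-[2,4-dimethoxy-6-(2,4,6-trimethoxyphenoxy)phenoxy]-2,6-dimethoxyphenoxy}-2,3,4-trimethoxybenzaldehyde | COc1cc(Oc2c(OC)cc(OC)cc2Oc2c(OC)cc(OC)cc2OC)cc(OC)c1Oc1cc(OC)c(OC)c(OC)c1C=O
F3 | step 7 | 6-{4-[2,4-dimethoxy-6-(2,4,6-trimethoxyphenoxy)phenoxy]-2,6-dimethoxyphenoxy}-2,3,4-trimethoxyphenyl formate | COc1cc(Oc2c(OC)cc(OC)cc2Oc2c(OC)cc(OC)cc2OC)cc(OC)c1Oc1cc(OC)c(OC)c(OC)c1OC=O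
F4 | step 7 | 6-{4-[2,4-dimethoxy-6-(2,4,6-trimethoxyphenoxy)phenoxy]-2,6-dimethoxyphenoxy}-2,3,4-trimethoxyphenol | COc1cc(Oc2c(OC)cc(OC)cc2Oc2c(OC)cc(OC)cc2OC)cc(OC)c1Oc1cc(OC)c(OC)c(OC)c1O
F5 | step 8 | 5-{4-[2,4-diacetoxy-6-(2,4,6-triacetoxyphenoxy)phenoxy]-2,6-diacetoxyphenoxy}-4-(3,4,5-triacetoxyphenoxy)benzene-1,2,3-triyl triacetate | CC(=O)Oc1cc(OC(C)=O)c(Oc2cc(OC(C)=O)cc(OC(C)=O)c2Oc2cc(OC(C)=O)c(Oc3cc(OC(C)=O)c(OC(C)=O)c(OC(C)=O)c3Oc3cc(OC(C)=O)c(OC(C)=O)c(OC(C)=O)c3)c(OC(C)=O)c2)c(OC(C)=O)c1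
F6 | step 3 | 2-(benzyloxy)-5-bromo-1,3-dimethoxybenzene | COc1cc(Br)cc(OC)c1OCc1ccccc1
F7 | step 3 | 2-(benzyloxy)-5-[2,4-dimethoxy-6-(2,4,6-trimethoxyphenoxy)phenoxy]-1,3-dimethoxybenzene | COc1cc(Oc2c(OC)cc(OC)cc2Oc2c(OC)cc(OC)cc2OC)cc(OC)c1OCc1ccccc1
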